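## Retrosynthetic overview

1. The C2′ isovalerate is introduced last on the free threo-triol, after masking the benzylic C1′-OH as a silyl ether; the triol comes from its 1′,2′-acetonide.
2. Key disconnection: the aryl–C1′ bond of that acetonide, formed by a visible-light Ni/photoredox decarboxylative arylation of a trans-dioxolane-4-carboxylic acid with 6-bromo-7-methoxycoumarin; C1′ is set trans to the C2′ substituent.
3. The dioxolane acid (C2′ stereocenter plus the CMe2OH group) comes from dimethyl 2,3-O-isopropylidene-D-tartrate by mono-saponification and MeMgBr addition.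
4. Ring order: the dioxolane ring is bought; the coumarin pyranone ring is closed first (Wittig/lactonisation of a salicylaldehyde), before the coupling; no ring is formed afterwards.

Assumption: 6-bromo-7-methoxycoumarin is not treated as a catalogue item and is made in one step. C1′–C3′ denote the side-chain carbons counted from the coumarin.

Stereochemical check: the target is (1′R,2′S), a threo diol. This maps onto D-(–)-tartaric acid (2S,3S): C2′ keeps its S descriptor, and C1′ becomes R when aryl replaces CO2H on the same face (CIP ranks of the two carbon substituents swap).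

## Route

Step 1
Reactants: 1 dimethyl (4S,5S)-2,2-dimethyl-1,3-dioxolane-4,5-dicarboxylate (dimethyl 2,3-O-isopropylidene-D-tartrate)
Product: 2 (4S,5S)-5-(methoxycarbonyl)-2,2-dimethyl-1,3-dioxolane-4-carboxylic acid
Conditions: KOH (1.0 equiv), MeOH, 0 °C to rt; then cold 1 M HCl to pH 3, EtOAc
Reagents that add atoms: potassium hydroxide, [K+].[OH-]
Why: Mono-saponification of a C2-symmetric diester stops cleanly at the mono-carboxylate, which is deactivated towards a second hydrolysis; no stereocenter is touched, and epimerisation would in any case give the disfavoured cis isomer, not the enantiomer.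

Step 2
Reactants: 2 (4S,5S)-5-(methoxycarbonyl)-2,2-dimethyl-1,3-dioxolane-4-carboxylic acid
Product: 4 (4S,5S)-5-(2-hydroxypropan-2-yl)-2,2-dimethyl-1,3-dioxolane-4-carboxylic acid, via (4S,5S)-5-acetyl-2,2-dimethyl-1,3-dioxolane-4-carboxylic acid 3 (not isolated)
Conditions: MeMgBr (3.5 equiv), THF, –20 °C to rt; then cold 1 M HCl to pH 3, EtOAc (salting out)
Reagents that add atoms: methylmagnesium bromide, C[Mg]Br
Why: Grignard double addition: the first equivalent forms the inert magnesium carboxylate and two more add to the methyl ester through the ketone; the C5 stereocenter (future C2′) is retained, and lactonisation is blocked because it would need a trans-fused bicyclo[3.3.0] lactone.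

Step 3
Reactants: 5 5-bromo-2-hydroxy-4-methoxybenzaldehyde
Product: 7 6-bromo-7-methoxy-2H-chromen-2-one, via ethyl (2E)-3-(5-bromo-2-hydroxy-4-methoxyphenyl)prop-2-enoate 6 (not isolated)
Conditions: Ph3P=CHCO2Et (1.2 equiv), N,N-diethylaniline, reflux (ca. 215 °C), 4 h
Reagents that add atoms: ethyl (triphenylphosphoranylidene)acetate, CCOC(=O)C=P(c1ccccc1)(c1ccccc1)c1ccccc1
Why: Wittig olefination followed by thermal E/Z isomerisation and lactonisation is the standard one-pot coumarin synthesis from salicylaldehydes; no stereocenter is involved.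

Step 4
Reactants: 4 (4S,5S)-5-(2-hydroxypropan-2-yl)-2,2-dimethyl-1,3-dioxolane-4-carboxylic acid; 7 6-bromo-7-methoxy-2H-chromen-2-one
Product: 8 6-[(4R,5S)-5-(2-hydroxypropan-2-yl)-2,2-dimethyl-1,3-dioxolan-4-yl]-7-methoxy-2H-chromen-2-one
Conditions: 4 (1.5 equiv), 7 (1.0 equiv), NiCl2·glyme (10 mol %), dtbbpy (15 mol %), 4CzIPN (3 mol %), Cs2CO3 (1.5 equiv), degassed DMA (0.05 M), 450 nm LEDs, 25 °C
Reagents that add atoms: none
Why: Proposed new method: a Ni/organophotoredox decarboxylative C(sp3)–C(sp2) arylation applied for the first time to a tartrate-derived dioxolane-4-carboxylic acid carrying an unprotected tertiary carbinol on the adjacent carbon, with a bromocoumarin (itself a triplet acceptor) as electrophile; excited 4CzIPN oxidises the caesium carboxylate, loss of CO2 gives the 1,3-dioxolan-4-yl radical (old stereocenter erased), which is captured by the (dtbbpy)Ni(Ar)Br complex from oxidative addition of 7 on the face anti to the bulky CMe2OH group, and reductive elimination from Ni(III) gives the trans (4R,5S) product, so C1′ is controlled by the tartrate-derived C2′; the coumarin does not absorb at 450 nm, energy transfer from 4CzIPN is about thermoneutral or uphill, and fast quenching by the carboxylate at high dilution of 7 should suppress [2+2] dimerisation; the closest known reaction types are the Ni/photoredox decarboxylative arylation of α-oxy acids with aryl bromides and the trans-selective Ni-catalysed arylation of tartrate-acetonide redox-active esters.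

Step 5
Reactants: 8 6-[(4R,5S)-5-(2-hydroxypropan-2-yl)-2,2-dimethyl-1,3-dioxolan-4-yl]-7-methoxy-2H-chromen-2-one
Product: 9 6-[(1R,2S)-1,2,3-trihydroxy-3-methylbutyl]-7-methoxy-2H-chromen-2-one
Conditions: AcOH/H2O (4:1), 40 °C; toluene azeotrope
Reagents that add atoms: none
Why: Acid-catalysed acetal hydrolysis cleaves only the bonds at the ketal carbon, so both C–O stereocenters keep their configuration; the weak acid avoids ionisation of the benzylic C–O bond.

Step 6
Reactants: 9 6-[(1R,2S)-1,2,3-trihydroxy-3-methylbutyl]-7-methoxy-2H-chromen-2-one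
Product: 10 6-[(1R,2S)-1-[(tert-butyldimethylsilyl)oxy]-2,3-dihydroxy-3-methylbutyl]-7-methoxy-2H-chromen-2-one
Conditions: TBSCl (1.1 equiv), imidazole (2.5 equiv), DMF, 0 °C
Reagents that add atoms: tert-butyldimethylsilyl chloride, CC(C)(C)[Si](C)(C)Cl
Why: Kinetic silylation goes to the least hindered hydroxyl, the benzylic C1′-OH; the C2′-OH sits next to the quaternary carbinol carbon and the tertiary OH is inert to TBSCl/imidazole.

Step 7
Reactants: 10 6-[(1R,2S)-1-[(tert-butyldimethylsilyl)oxy]-2,3-dihydroxy-3-methylbutyl]-7-methoxy-2H-chromen-2-one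
Product: 11 (1R,2S)-1-[(tert-butyldimethylsilyl)oxy]-3-hydroxy-1-(7-methoxy-2-oxo-2H-chromen-6-yl)-3-methylbutan-2-yl 3-methylbutanoate
Conditions: (iBuCO)2O (2.0 equiv), DMAP (0.3 equiv), Et3N (3 equiv), CH2Cl2, rt, 16 h
Reagents that add atoms: 3-methylbutanoic (isovaleric) anhydride, CC(C)CC(=O)OC(=O)CC(C)C
Why: DMAP-catalysed (Steglich-type) acylation of the only free secondary hydroxyl; the tertiary OH does not acylate at room temperature and no stereocenter is affected.

Step 8
Reactants: 11 (1R,2S)-1-[(tert-butyldimethylsilyl)oxy]-3-hydroxy-1-(7-methoxy-2-oxo-2H-chromen-6-yl)-3-methylbutan-2-yl 3-methylbutanoate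
Product: 12 (1R,2S)-1,3-dihydroxy-1-(7-methoxy-2-oxo-2H-chromen-6-yl)-3-methylbutan-2-yl 3-methylbutanoate (CNP0260807.1)
Conditions: HF·pyridine, THF/pyridine, 0 °C to rt
Reagents that add atoms: none
Why: Fluoride-mediated Si–O cleavage under buffered, mildly acidic conditions removes the TBS group without the base-catalysed 1,2-acyl migration that TBAF could cause; the ester and lactone are untouched.

## Compound list

1 | dimethyl (4S,5S)-2,2-dimethyl-1,3-dioxolane-4,5-dicarboxylate | COC(=O)[C@H]1OC(C)(C)O[C@@H]1C(=O)OC | starting material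
2 | (4S,5S)-5-(methoxycarbonyl)-2,2-dimethyl-1,3-dioxolane-4-carboxylic acid | OC(=O)[C@H]1OC(C)(C)O[C@@H]1C(=O)OC | intermediate
3 | (4S,5S)-5-acetyl-2,2-dimethyl-1,3-dioxolane-4-carboxylic acid (present as its magnesium carboxylate) | OC(=O)[C@H]1OC(C)(C)O[C@@H]1C(C)=O | intermediate (not isolated)
4 | (4S,5S)-5-(2-hydroxypropan-2-yl)-2,2-dimethyl-1,3-dioxolane-4-carboxylic acid | OC(=O)[C@H]1OC(C)(C)O[C@@H]1C(C)(C)O | intermediate
5 | 5-bromo-2-hydroxy-4-methoxybenzaldehyde | COc1cc(O)c(C=O)cc1Br | starting material
6 | ethyl (2E)-3-(5-bromo-2-hydroxy-4-methoxyphenyl)prop-2-enoate | CCOC(=O)/C=C/c1cc(Br)c(OC)cc1O | intermediate (not isolated)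
7 | 6-bromo-7-methoxy-2H-chromen-2-one | COc1cc2oc(=O)ccc2cc1Br | intermediate
8 | 6-[(4R,5S)-5-(2-hydroxypropan-2-yl)-2,2-dimethyl-1,3-dioxolan-4-yl]-7-methoxy-2H-chromen-2-one | COc1cc2oc(=O)ccc2cc1[C@H]3OC(C)(C)O[C@@H]3C(C)(C)O | intermediate
9 | 6-[(1R,2S)-1,2,3-trihydroxy-3-methylbutyl]-7-methoxy-2H-chromen-2-one | COc1cc2oc(=O)ccc2cc1[C@@H](O)[C@H](O)C(C)(C)O | intermediate
10 | 6-[(1R,2S)-1-[(tert-butyldimethylsilyl)oxy]-2,3-dihydroxy-3-methylbutyl]-7-methoxy-2H-chromen-2-one | COc1cc2oc(=O)ccc2cc1[C@@H](O[Si](C)(C)C(C)(C)C)[C@H](O)C(C)(C)O | intermediate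
11 | (1R,2S)-1-[(tert-butyldimethylsilyl)oxy]-3-hydroxy-1-(7-methoxy-2-oxo-2H-chromen-6-yl)-3-methylbutan-2-yl 3-methylbutanoate | COc1cc2oc(=O)ccc2cc1[C@@H](O[Si](C)(C)C(C)(C)C)[C@H](OC(=O)CC(C)C)C(C)(C)O | intermediate
12 | (1R,2S)-1,3-dihydroxy-1-(7-methoxy-2-oxo-2H-chromen-6-yl)-3-methylbutan-2-yl 3-methylbutanoate | COc1cc2oc(=O)ccc2cc1[C@@H](O)[C@H](OC(=O)CC(C)C)C(C)(C)O | target

## Step count and risks

Total steps: 8. Longest linear sequence: 7 (1 → 2 → 4 → 8 → 9 → 10 → 11 → 12); step 3 is the one-step side branch to 7.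

Steps most likely to fail:

**Step 4 (the proposed new coupling).** Risks are triplet sensitisation of the coumarin ([2+2] dimers), protodecarboxylation of 4, and lower trans selectivity than expected. The fallback uses known thermal chemistry and sets out from 4. The acid is esterified with N-hydroxyphthalimide (DIC, cat. DMAP, CH2Cl2) to give the redox-active ester 1,3-dioxoisoindolin-2-yl (4S,5S)-5-(2-hydroxypropan-2-yl)-2,2-dimethyl-1,3-dioxolane-4-carboxylate F1. F1 is then coupled with 7 in the dark by the established Ni-catalysed reductive decarboxylative arylation of redox-active esters (NiBr2·glyme/dtbbpy, Zn powder, DMA). The same dioxolanyl radical is captured trans, and the route is rejoined at 8.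

**Step 6 (regioselective mono-silylation of C1′-OH over C2′-OH).** If the kinetic preference is poor, the protect–acylate–deprotect sequence is replaced by intramolecular acyl delivery, setting out from 9. Triol 9 is treated with trimethyl orthoisovalerate (cat. CSA, CH2Cl2) to give the cyclic orthoester 6-[(4R,5S)-5-(2-hydroxypropan-2-yl)-2-methoxy-2-(2-methylpropyl)-1,3-dioxolan-4-yl]-7-methoxy-2H-chromen-2-one F2 (epimers at the ortho carbon). Mild hydrolysis in situ (80 % aq. AcOH, rt) then opens it. Kinetic opening of cyclic orthoesters normally leaves the ester on the more hindered oxygen, here O2′, but this is an extrapolation to this substrate. The fallback rejoins at 12 and bypasses 10 and 11; any O1′ isomer is separated and recycled to 9 by methanolysis.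

**Step 2 (Grignard addition in the presence of a magnesium carboxylate, and isolation of a very polar hydroxy acid).** If addition stalls at ketone 3 or recovery is poor, the order of desymmetrisation is reversed, setting out from 1. MeMgBr (2.1 equiv, THF, –78 to –20 °C) is added to diester 1 to convert one ester only, giving methyl (4S,5S)-5-(2-hydroxypropan-2-yl)-2,2-dimethyl-1,3-dioxolane-4-carboxylate F3, separated from unreacted 1 and the bis-adduct. Saponification (LiOH, THF/H2O, 0 °C) then rejoins the route at 4.

## Further compounds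

F1 | step 4 | 1,3-dioxoisoindolin-2-yl (4S,5S)-5-(2-hydroxypropan-2-yl)-2,2-dimethyl-1,3-dioxolane-4-carboxylate | O=C(ON1C(=O)c2ccccc2C1=O)[C@H]1OC(C)(C)O[C@@H]1C(C)(C)O
F2 | step 6 | 6-[(4R,5S)-5-(2-hydroxypropan-2-yl)-2-methoxy-2-(2-methylpropyl)-1,3-dioxolan-4-yl]-7-methoxy-2H-chromen-2-one | COc1cc2oc(=O)ccc2cc1[C@H]3OC(CC(C)C)(OC)O[C@@H]3C(C)(C)O
F3 | step 2 | methyl (4S,5S)-5-(2-hydroxypropan-2-yl)-2,2-dimethyl-1,3-dioxolane-4-carboxylate | COC(=O)[C@H]1OC(C)(C)O[C@@H]1C(C)(C)O
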